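The numbers in the tables were generated by integration on assumed constants; scatter was added.

In the noon run 51.1% of the starting material is already quenched substrate at 6.00 min, against 0.8% target, so the clock to watch in this recipe is the quench.

| setting | autumn | noon | spring | flask |
|---|---|---|---|---|
| starting material | 0.30 M | 0.30 M | 0.30 M | 0.30 M |
| coupling partner | 0.60 M | 0.60 M | 0.90 M | 0.600 M |
| transfer agent | 0.030 M | 0.030 M | 0.030 M | 0.0300 M |
| protic impurity | 0.20 M | 0.45 M | 0.30 M | 0.300 M |
| initiator | 3 mM | 3 mM | 3 mM | 3.0 mM |
| remark | run made earlier | run made earlier | run made earlier |  |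
| time |  |  |  | 2.5 h |

| run | time / min | target / % | quenched substrate / % |
|---|---|---|---|
| autumn | 10.0 | 0.3 | 36.3 |
| autumn | 15.0 | 1.2 | 42.8 |
| autumn | 20.0 | 0 | 50.1 |
| autumn | 30.0 | 2.3 | 54.8 |
| autumn | 50.0 | 2.6 | 62.2 |
| autumn | 80.0 | 2.2 | 64.4 |
| autumn | 120 | 3.9 | 65.8 |
| noon | 6.00 | 0.8 | 51.1 |
| noon | 20.0 | 1.1 | 82.9 |
| noon | 30.0 | 0.1 | 91.0 |
| noon | 50.0 | 2.1 | 94.8 |
| noon | 80.0 | 3.8 | 94.9 |
| noon | 90.0 | 2.9 | 97.0 |
| noon | 120 | 2.0 | 96.1 |
| spring | 10.0 | 2.0 | 50.6 |
| spring | 30.0 | 1.4 | 74.3 |
| spring | 60.0 | 5.3 | 83.9 |
| spring | 80.0 | 6.2 | 86.9 |
| spring | 120 | 4.4 | 90.5 |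

(readings scatter by 1 percentage point)



* target present at 2.5 h, in percent of the starting material charged
* quenched substrate present at 2.5 h, in percent of the starting material charged
* starting material present at 2.5 h, in percent of the starting material charged

The autumn run levels off near 65.8%, and its impurity charge is 66.7% of its starting material, so one impurity takes one starting material. We therefore work with fractions left. For a second-order quench, the logarithm of the impurity fraction left over the starting-material fraction left grows as rate constant times charge difference times time. The first noon reading then gives the quench constant, the rate constant of starting material with impurity, as 0.00584 M⁻¹ s⁻¹.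

But the flask has equal charges, so that difference vanishes and the fraction left becomes one over one plus constant times charge times time, which is 5.96% at 2.5 h. We assume that target formation takes starting material but no impurity, and the late noon readings put it near 2.70%. Splitting that gap evenly about the fraction left, we expect 4.61% starting material and 92.7% quenched substrate.

The forecast, calling the target “a small side channel”, gives 3.3% target, above ours, with 91.9% quenched substrate and 4.8% starting material.

The flask gives 3.12% target, 91.5% quenched substrate and 3.51% starting material.

    initiator → 2 initiating radical (k = 0.0210 min⁻¹)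
    starting material + initiating radical → capped initiator + first chain carrier (k = 7.40 × 10⁵ M⁻¹ s⁻¹)
    coupling partner + first chain carrier → target + second chain carrier (k = 54000 M⁻¹ s⁻¹)
    starting material + second chain carrier → released group + first chain carrier (k = 10000 M⁻¹ s⁻¹)
    transfer agent + first chain carrier → side product + idle radical (kL = 7.30 × 10⁵ M⁻¹ s⁻¹)
    2 idle radical → ended radicals (k = 7.00 × 10⁶ M⁻¹ s⁻¹)
    2 first chain carrier → ended chains A (k = 4.00 × 10⁸ M⁻¹ s⁻¹)
    2 second chain carrier → ended chains B (k = 1.00 × 10⁶ M⁻¹ s⁻¹)
    starting material + protic impurity → quenched substrate (k = 0.340 M⁻¹ min⁻¹)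
    crystals ⇌ released group, rate k10*(cs10 - [released group]) while solid is left; crystals form when [released group] > cs10 (solubility = 33.0 mM, k = 2.30 min⁻¹)

In the flask at 2.5 h, impurity stands at 8.55% of its charge and starting material at 3.51%. Their mean is 6.03%, and their gap of 5 percentage points equals in amount the target plus 1.91% side product. The target stays small mainly because the transfer agent diverts the first chain carrier: the same flask without that step gives 81.3% target instead of 3.12%.

In the neighbour flask with 0.75 M of starting material, the logarithm of the starting-material fraction left over the impurity fraction left reaches 23.7, which marks impurity as the limiting reagent of the quench and leaves 60.0% starting material before the chain's take. The computed neighbour flask holds 58.0% starting material and 40.0% quenched substrate, with impurity gone at 0%.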